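The constants of this flask don't need equal care, so I sort them before I reckon.

    substrate + coupling partner → target (k1 = 0.29 L mol⁻¹ s⁻¹)
    substrate + 2 coupling partner → side product (k2 = 9.8 L² mol⁻² s⁻¹)
    solid reagent ⇌ coupling partner, rate k3*(cs3 - [coupling partner]) while solid is left; crystals form when [coupling partner] > cs3 (cs3 = 44 mM, k3 = 5.5 × 10⁻⁴ s⁻¹)
    coupling partner + target → over-reaction product (k4 = 0.013 L mol⁻¹ s⁻¹)
    crystals ⇌ target, rate k5*(cs5 - [target]) while solid is left; crystals form when [target] > cs5 (cs5 = 31 mM, k5 = 0.037 s⁻¹)

substrate 0.050 M; solid reagent 0.0750 M; time 20 min

- target is meant together with its crystals
- two of one species on the left: rate k times its square, two consumed each time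
- solid, in amounts per volume of the solution: solid reagent, crystals
- at the start none of the solid reagent is in solution
- run time (flask): 20 min

- the target standing at 20 min, as a percentage of the substrate charged
- the side product standing at 20 min, as a percentage of the substrate charged

The target-forming step would halve the coupling partner in 0.797 min at the charged substrate, while dissolution closes half its gap to saturation in 21.0 min, so the partner is used as it arrives and dissolution is the rate-limiting step. In powers of ten, the exponents −0.180 (dissolution coefficient times time) and −0.0555 (solubility over substrate charge) add up to −0.236, which is the power of ten of 58.1 %: this is the delivery ceiling, the share of the substrate charge that dissolves in the run into a solution empty of coupling partner.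

| Mark | Share of substrate charge |
|---|---|
| delivery ceiling | 58.1 % |
| target at which crystals form | 62.0 % |
| solid reagent charged | 150 % |

The dissolution coefficient and the solubility must be known well: an error in either passes to the target at weight one and to the side product at weight two. The coupling constant reaches the target through the partner's resting level at the charged substrate, 3.34 % of the charge, which trims delivery by 3.79 %. The coupling constant and the side-reaction constant both move the side product, through a selectivity factor of 17.7 reckoned at the charged substrate. The over-reaction constant is 0.0448 of the coupling constant, so I drop that step from this reckoning. In this flask the ceiling stays below the crystal mark, so I reckon without crystals up to the asked time.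

Trimmed delivery less the resting level leaves 52.5 % turned over. Each target takes one partner and each side product two, so I commit to 47.2 % target and 2.66 % side product.

The forecast gives 43 % target, less than my figure, and 3 % side product, more than mine, with conversion “capped at roughly half”.

The flask gives 44.2 % target and 2.71 % side product. At 20.0 min its solid reagent stands at 62.8 % of its own charge, so 55.8 % of the substrate charge has dissolved, less than the ceiling of 58.1 %. In the neighbour flask read at 30 min, the ceiling is 87.1 %, above the crystal mark. There 82.9 % of the substrate charge has dissolved, the target stands at 63.1 %, and crystals, counted in that target, hold 0.497 % of the substrate charge.

The constants used here are made up.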